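**Retrosynthetic overview**

1. Locants: naphthalene C1–C8 (oxygen on C1, C3, C6, C8; side chain on C5); Ca = CH(CH3) on C5, Cb = the next CH (bears the aroyl group), Cc = the CH(CH3) after it; ring A = the benzoyl ring inside the ten-membered ring, ring E = the 2,6-dioxygenated phenyl.
2. Last disconnection, the six-membered carbocycle C4–C4a–C5–Ca–Cb–C(aryl): bond C4–C(aryl), made from the ring E ketone on Cb of macrocyclic diketone 18. It is possible because C4 is ortho to the oxygen on C3 and para to the oxygen on C1 (a vinylogous beta-diketone carbon), lies 1,5 to the ketone carbon across the peri gap, and the C1 oxygen lets the carbinol lose water to the dienone of the target. Global O-demethylation triggers the closure and equilibrates Cb.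
3. Ten-membered ring: intramolecular SNAr of the C6 naphthol onto the 2-fluoroaryl ketone (ring A) of 17. Cb–Cc bond and Cc: anti-selective Michael addition of the Z-enolate of ketone 11 to enone 16.
4. Ketone 11 and Ca: a temporary lactone ring (benzocoumarin on O6/C5), reduced enantioselectively with copper hydride and opened by 2,6-dimethoxyphenyllithium. The naphthalene comes from a Claisen cyclisation of keto ester 2.
5. Ring order: second naphthalene ring, then temporary lactone (later opened), then ten-membered ring, then the six-membered carbocycle (last).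

Key step: step 11

Remark: Cb is epimerisable; the configuration drawn for 17 and 18 is the one expected kinetically. It is assumed that the target (this tautomer, with trans substituents on Ca and Cb) is the thermodynamic form, so Cb is finally set under equilibrium control in step 11.

**Route**

Step 1
Reactants: 1 methyl 2-(3,5-dimethoxyphenyl)acetate
Product: 2 methyl 2-(2-acetyl-3,5-dimethoxyphenyl)acetate
Conditions: Ac2O, Sc(OTf)3 (10 mol %), MeNO2, 50 °C
Reagents that add atoms: acetic anhydride, CC(=O)OC(C)=O
Why: Friedel–Crafts acylation of the doubly activated ring should go para to one methoxy group (C2, equivalent to C6) and not to the doubly flanked C4, and the catalytic triflate avoids ether cleavage.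

Step 2
Reactants: 2 methyl 2-(2-acetyl-3,5-dimethoxyphenyl)acetate
Product: 4 1,3,6,8-tetramethoxynaphthalene, via 6,8-dimethoxynaphthalene-1,3-diol 3 (not isolated)
Conditions: NaH, DMF, 0 °C to rt; then Me2SO4, 0 °C to rt
Reagents that add atoms: dimethyl sulfate, COS(=O)(=O)OC
Why: Intramolecular Claisen (Dieckmann-type) condensation of the methyl ketone enolate onto the ester closes the second ring as a 1,3-diketone that aromatises to the naphthalene-1,3-diolate, which the hard electrophile O-methylates in the same flask.

Step 3
Reactants: 4 1,3,6,8-tetramethoxynaphthalene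
Product: 6 1-(2-hydroxy-4,5,7-trimethoxynaphthalen-1-yl)ethan-1-one, via 1-(2,4,5,7-tetramethoxynaphthalen-1-yl)ethan-1-one 5 (not isolated)
Conditions: AcCl, AlCl3, CH2Cl2, 0 °C to rt
Reagents that add atoms: acetyl chloride, CC(Cl)=O
Why: Friedel–Crafts acylation should take the alpha position C4 (para to the C1 and ortho to the C3 methoxy group; C4 and C5 are equivalent in the symmetric substrate), after which AlCl3 cleaves only the methyl ether ortho to the new carbonyl through a six-membered chelate.

Step 4
Reactants: 6 1-(2-hydroxy-4,5,7-trimethoxynaphthalen-1-yl)ethan-1-one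
Product: 7 6,7,9-trimethoxy-1-methyl-3H-benzo[f]chromen-3-one
Conditions: Ph3P=CHCO2Et, PhNEt2, 190 °C
Reagents that add atoms: ethyl (triphenylphosphoranylidene)acetate, CCOC(=O)C=P(c1ccccc1)(c1ccccc1)c1ccccc1
Why: Transesterification of the phenol by the stabilised ylide followed by intramolecular Wittig olefination of the ketone (Wittig lactonisation of ortho-hydroxyaryl ketones) should give the coumarin, the alkene geometry being fixed by the ring.

Step 5
Reactants: 7 6,7,9-trimethoxy-1-methyl-3H-benzo[f]chromen-3-one
Product: 8 (1R)-6,7,9-trimethoxy-1-methyl-1,2-dihydro-3H-benzo[f]chromen-3-one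
Conditions: Cu(OAc)2·H2O (3 mol %), (S)-DTBM-SEGPHOS (3 mol %), (EtO)2MeSiH, t-BuOH, toluene, 0 °C to rt
Reagents that add atoms: none
Why: Copper hydride asymmetric conjugate reduction of a beta,beta-disubstituted unsaturated lactone delivers hydride to one face of the beta carbon and sets Ca; the ligand enantiomer is the one that should give (R), and the antipodal ligand is used if the facial sense proves opposite.

Step 6
Reactants: 8 (1R)-6,7,9-trimethoxy-1-methyl-1,2-dihydro-3H-benzo[f]chromen-3-one; 9 1,3-dimethoxybenzene
Product: 11 (3R)-1-(2,6-dimethoxyphenyl)-3-(2-hydroxy-4,5,7-trimethoxynaphthalen-1-yl)butan-1-one, via (2,6-dimethoxyphenyl)lithium 10 (not isolated)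
Conditions: 9, n-BuLi, THF, 0 °C to rt; then 8 (0.45 equiv), −78 to −20 °C; NH4Cl (aq)
Reagents that add atoms: none
Why: Directed ortho-lithiation between the two methoxy groups and acyl substitution on the aryl ester (the lactone) expel the naphtholate and open the temporary ring; the di-ortho-substituted ketone, enolised by the second equivalent of 10, should resist a second addition, and Ca is not touched.

Step 7
Reactants: 12 1-fluoro-3-methoxybenzene; 13 (E)-but-2-enal
Product: 15 (E)-1-(2-fluoro-6-methoxyphenyl)but-2-en-1-ol (racemic), via (2-fluoro-6-methoxyphenyl)lithium 14 (not isolated)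
Conditions: 12, n-BuLi, THF, −78 °C; then 13, −78 °C; NH4Cl (aq)
Reagents that add atoms: none
Why: Ortho-lithiation at the carbon between fluorine and methoxy (kept at −78 °C to prevent benzyne formation) and 1,2-addition to the enal give the allylic alcohol.

Step 8
Reactants: 15 (E)-1-(2-fluoro-6-methoxyphenyl)but-2-en-1-ol
Product: 16 (E)-1-(2-fluoro-6-methoxyphenyl)but-2-en-1-one
Conditions: MnO2, CH2Cl2, rt
Reagents that add atoms: none
Why: MnO2 oxidises the allylic, benzylic alcohol selectively to the (E)-enone.

Step 9
Reactants: 11 (3R)-1-(2,6-dimethoxyphenyl)-3-(2-hydroxy-4,5,7-trimethoxynaphthalen-1-yl)butan-1-one; 16 (E)-1-(2-fluoro-6-methoxyphenyl)but-2-en-1-one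
Product: 17 (2R,3S)-1-(2,6-dimethoxyphenyl)-5-(2-fluoro-6-methoxyphenyl)-2-[(1R)-1-(2-hydroxy-4,5,7-trimethoxynaphthalen-1-yl)ethyl]-3-methylpentane-1,5-dione
Conditions: LiHMDS (2.2 equiv), THF, −78 °C; then 16, −78 °C; AcOH, −78 °C
Reagents that add atoms: none
Why: Kinetic Michael addition of the Z-lithium enolate (phenoxide–enolate dianion) to the (E)-enone through a closed, lithium-bridged transition state should give the anti adduct, as Z enolates of bulky aryl ketones do; the enolate is attacked anti to the naphthyl group with the hydrogen on Ca in the enolate plane (allylic 1,3-strain), so Ca sets Cb and, through the anti topicity, Cc.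

Step 10
Reactants: 17 (2R,3S)-1-(2,6-dimethoxyphenyl)-5-(2-fluoro-6-methoxyphenyl)-2-[(1R)-1-(2-hydroxy-4,5,7-trimethoxynaphthalen-1-yl)ethyl]-3-methylpentane-1,5-dione
Product: 18 hexa-O-methyl macrocyclic diketone (ten-membered diaryl ether ring; (R) at Ca, (R) at Cb, (S) at Cc)
Conditions: Cs2CO3, DMF (0.005 M), 70 °C
Reagents that add atoms: none
Why: Intramolecular SNAr (addition–elimination) of the caesium naphtholate on the fluoroarene activated by the ortho carbonyl, under high dilution, closes the ten-membered diaryl ether ring; only the phenol is deprotonated to a useful extent, and epimerisation at Cb here is harmless because step 11 equilibrates it.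

Step 11
Reactants: 18 hexa-O-methyl macrocyclic diketone
Product: 21 target CNP0225737.1, via hexaphenol macrocyclic diketone 19 (not isolated), via tertiary carbinol 20 (not isolated)
Conditions: BBr3 (excess), CH2Cl2, −78 °C to rt; then MeOH, aq. HCl, 40 °C
Reagents that add atoms: none
Why: BBr3 cleaves the six aryl methyl ethers (hexaphenol 19); the freed naphthalene-1,3-diol then attacks the acid-activated ring E ketone through C4 (intramolecular Friedel–Crafts hydroxyalkylation) to give carbinol 20, which ionises with the help of the para oxygen on C1 and loses water to the 3-hydroxy-1-oxo dienone (para-quinone methide) array of the target. The closest known reaction types are the Bradsher-type cyclodehydration of aryl ketones onto electron-rich arenes and the acid-mediated peri-annulation of naphthols to phenalenones, here run after a standard BBr3 global demethylation. The ring closes in a 6-exo-trig mode (C4 onto the exocyclic C=O; ring atoms C4, C4a, C5, Ca, Cb and the carbonyl carbon). Cb, alpha to the ketone before and vinylogous to the dienone after ring closure, equilibrates under the acidic conditions and should settle trans to the methyl on Ca (both pseudoaxial): the Ca methyl avoids allylic strain with the C6 aryloxy group and the ten-membered ring needs the Cb–Cc bond out of the naphthalene plane. The step needs C4 to react with this ketone only: C4 is the one nucleophilic carbon that reaches a carbonyl through a six-membered transition state, attack of C7 on the ring A ketone would give a xanthene bridged like a [5]metacyclophane, C2 is out of reach, and O6, tied up in the diaryl ether, cannot form a chromene.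

**Compound list**

1 | methyl 2-(3,5-dimethoxyphenyl)acetate | COC(=O)Cc1cc(OC)cc(OC)c1 | starting material
2 | methyl 2-(2-acetyl-3,5-dimethoxyphenyl)acetate | COC(=O)Cc1cc(OC)cc(OC)c1C(C)=O | intermediate
3 | 6,8-dimethoxynaphthalene-1,3-diol (formed in the flask) | COc1cc(OC)c2c(O)cc(O)cc2c1 | intermediate
4 | 1,3,6,8-tetramethoxynaphthalene | COc1cc(OC)c2c(OC)cc(OC)cc2c1 | intermediate
5 | 1-(2,4,5,7-tetramethoxynaphthalen-1-yl)ethan-1-one (formed in the flask) | CC(=O)c1c(OC)cc(OC)c2c(OC)cc(OC)cc12 | intermediate
6 | 1-(2-hydroxy-4,5,7-trimethoxynaphthalen-1-yl)ethan-1-one | CC(=O)c1c(O)cc(OC)c2c(OC)cc(OC)cc12 | intermediate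
7 | 6,7,9-trimethoxy-1-methyl-3H-benzo[f]chromen-3-one | CC1=CC(=O)Oc2cc(OC)c3c(OC)cc(OC)cc3c21 | intermediate
8 | (1R)-6,7,9-trimethoxy-1-methyl-1,2-dihydro-3H-benzo[f]chromen-3-one | C[C@@H]1CC(=O)Oc2cc(OC)c3c(OC)cc(OC)cc3c21 | intermediate
9 | 1,3-dimethoxybenzene | COc1cccc(OC)c1 | starting material
10 | (2,6-dimethoxyphenyl)lithium (formed in the flask) | [Li]c1c(OC)cccc1OC | intermediate
11 | (3R)-1-(2,6-dimethoxyphenyl)-3-(2-hydroxy-4,5,7-trimethoxynaphthalen-1-yl)butan-1-one | C[C@H](CC(=O)c1c(OC)cccc1OC)c1c(O)cc(OC)c2c(OC)cc(OC)cc12 | intermediate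
12 | 1-fluoro-3-methoxybenzene | COc1cccc(F)c1 | starting material
13 | (E)-but-2-enal | C/C=C/C=O | starting material
14 | (2-fluoro-6-methoxyphenyl)lithium (formed in the flask) | [Li]c1c(F)cccc1OC | intermediate
15 | (E)-1-(2-fluoro-6-methoxyphenyl)but-2-en-1-ol, racemic | C/C=C/C(O)c1c(F)cccc1OC | intermediate
16 | (E)-1-(2-fluoro-6-methoxyphenyl)but-2-en-1-one | C/C=C/C(=O)c1c(F)cccc1OC | intermediate
17 | (2R,3S)-1-(2,6-dimethoxyphenyl)-5-(2-fluoro-6-methoxyphenyl)-2-[(1R)-1-(2-hydroxy-4,5,7-trimethoxynaphthalen-1-yl)ethyl]-3-methylpentane-1,5-dione | C[C@@H](CC(=O)c1c(OC)cccc1F)[C@H]([C@@H](C)c1c(O)cc(OC)c2c(OC)cc(OC)cc12)C(=O)c1c(OC)cccc1OC | intermediate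
18 | hexa-O-methyl macrocyclic diketone: ten-membered ring (ring A ipso carbon, C=O, CH2, Cc, Cb, Ca, naphthalene C5, C6, O, ring A ortho carbon), 2,6-dimethoxybenzoyl on Cb, methoxy on naphthalene C1, C3, C8 and on ring A; (R) at Ca, (R) at Cb, (S) at Cc | C[C@H]1CC(=O)c2c(OC)cccc2Oc2cc(OC)c3c(OC)cc(OC)cc3c2[C@H](C)[C@@H]1C(=O)c1c(OC)cccc1OC | intermediate
19 | hexaphenol macrocyclic diketone (18 with all six methyl ethers cleaved; formed in the flask) | C[C@H]1CC(=O)c2c(O)cccc2Oc2cc(O)c3c(O)cc(O)cc3c2[C@H](C)[C@@H]1C(=O)c1c(O)cccc1O | intermediate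
20 | tertiary carbinol (19 after bond formation between naphthalene C4 and the ring E carbonyl carbon; carbinol configuration not defined; formed in the flask) | C[C@H]1CC(=O)c2c(O)cccc2Oc2cc(O)c3c(O)cc(O)c4c3c2[C@H](C)[C@@H]1C4(O)c1c(O)cccc1O | intermediate
21 | target CNP0225737.1; (R) at Ca, (R) at Cb, (S) at Cc | C[C@H]1CC(=O)c2c(O)cccc2Oc2cc(O)c3c4c2[C@H](C)[C@@H]1C(c1c(O)cccc1O)=C4C(O)=CC3=O | target

**Step count and risks**

Total step count: 11. Longest linear sequence: 9 steps (steps 1–6, 9, 10, 11).

Steps most likely to fail:

Step 10. Ring closure to the strained ten-membered ring may be slow at a fluoride activated only by a twisted carbonyl, so that intermolecular etherification and base-induced retro-Michael cleavage of the 1,5-diketone compete. The fallback sets out from 11 and comes back at 18, and closes the same ring by copper-catalysed coupling of an unactivated aryl bromide. Commercial 2-bromo-6-methoxybenzaldehyde and prop-1-enylmagnesium bromide should give (E)-1-(2-bromo-6-methoxyphenyl)but-2-en-1-ol F3 (alkene equilibrated with catalytic iodine at the enone stage). MnO2 should then give (E)-1-(2-bromo-6-methoxyphenyl)but-2-en-1-one F4. The Michael addition of step 9, run with 11 and F4, should give the bromo analogue of 17 F5. An intramolecular Ullmann ether synthesis (CuI, N,N-dimethylglycine, Cs2CO3, dioxane, 90 °C, high dilution) should close the ring to 18.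

Step 9. Poor facial selectivity at the enolate carbon relative to Ca, or erosion of the anti topicity, would give the epimer at Cc, which no later step can correct. The fallback sets out from 8 and comes back at 17, and puts the nucleophilic carbon into a ring. LiHMDS and Me3SiCl (THF, −78 °C) should convert 8 into its trimethylsilyl ketene acetal F1. A Mukaiyama–Michael addition of F1 to 16 (TiCl4, CH2Cl2, −78 °C) runs through an open transition state, which should favour the anti adduct, and the ring forces attack anti to the methyl group; the product is the trans lactone ketone F2. Treatment of F2 with LiHMDS (1 equiv, −78 °C, masks the fluoroaryl ketone as its enolate) and then with aryllithium 10 should open the lactone to 17.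

Step 11. Incomplete or unselective ether cleavage and acid-induced decomposition of the polyphenol may accompany the ring closure. The fallback sets out from 18 and comes back at 21, and separates the two events. MsOH in CH2Cl2 at rt should effect the cyclodehydration at the methyl ether stage and give the hexa-O-methyl 1H-phenalene F6, with a tetrasubstituted alkene between Cb and the aryl-bearing carbon. Demethylation with AlCl3 and EtSH (CH2Cl2, 0 °C to rt) should give the hexaphenol, whose proton shift to Cb gives 21.

Further compounds
F1 | step 9 | trimethylsilyl ketene acetal of lactone 8: (1R)-6,7,9-trimethoxy-1-methyl-3-(trimethylsilyloxy)-1H-benzo[f]chromene | C[C@@H]1C=C(O[Si](C)(C)C)Oc2cc(OC)c3c(OC)cc(OC)cc3c21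
F2 | step 9 | (1R,2R)-2-[(2S)-4-(2-fluoro-6-methoxyphenyl)-4-oxobutan-2-yl]-6,7,9-trimethoxy-1-methyl-1,2-dihydro-3H-benzo[f]chromen-3-one | C[C@@H](CC(=O)c1c(OC)cccc1F)[C@H]1C(=O)Oc2cc(OC)c3c(OC)cc(OC)cc3c2[C@@H]1C
F3 | step 10 | (E)-1-(2-bromo-6-methoxyphenyl)but-2-en-1-ol, racemic | C/C=C/C(O)c1c(Br)cccc1OC
F4 | step 10 | (E)-1-(2-bromo-6-methoxyphenyl)but-2-en-1-one | C/C=C/C(=O)c1c(Br)cccc1OC
F5 | step 10 | (2R,3S)-5-(2-bromo-6-methoxyphenyl)-1-(2,6-dimethoxyphenyl)-2-[(1R)-1-(2-hydroxy-4,5,7-trimethoxynaphthalen-1-yl)ethyl]-3-methylpentane-1,5-dione | C[C@@H](CC(=O)c1c(OC)cccc1Br)[C@H]([C@@H](C)c1c(O)cc(OC)c2c(OC)cc(OC)cc12)C(=O)c1c(OC)cccc1OC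
F6 | step 11 | hexa-O-methyl 1H-phenalene (18 after ring closure and loss of water; alkene between Cb and the aryl-bearing carbon; Ca and Cc as in 18) | C[C@H]1CC(=O)c2c(OC)cccc2Oc2cc(OC)c3c(OC)cc(OC)c4c3c2[C@H](C)C1=C4c1c(OC)cccc1OC
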